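**Retrosynthetic overview**

1. 22 ⇐ 21 (acetylation) ⇐ 16 by two-carbon Wittig homologation of the C1 carbinol, 1,2-reduction and hydrogenation of the chain alkene; 16 ⇐ 15 by hydroxyl-directed hydrogenation of C4=C5, which sets C5.
2. 15 ⇐ 14 ⇐ 7 + 13: auxiliary-controlled endo Diels–Alder reaction of a Z 1,1,2-trisubstituted butadiene that already carries the umbelliferyl ether with an N-(4-methylpenta-2,3-dienoyl)oxazolidinone; it forms C2–C3 and C1–C6, and with them the ring, quaternary C6, the C1 stereocentre and the isopropylidene.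
3. Enabling feature: in the cyclohexane ring (C1 = CH carrying the side chain, C2 = isopropylidene carbon, C3 and C4 = CH2, C5 = CHMe, C6 = quaternary carbon) the pair C1–C2 with its exocyclic C=CMe2 is what addition across the proximal double bond of a 1,1-dimethylallene leaves behind, and C3–C6 are the four carbons of a diene whose new C4=C5 bond is saturated afterwards.
4. 7 ⇐ but-2-yn-1-ol (anti-carbomagnesiation/iodination, Stille vinylation, Mitsunobu etherification with umbelliferone while the carbinol is still allylic); 13 ⇐ a chloroacetyl oxazolidinone (ylide formation, Wittig reaction with dimethylketene).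
5. Ring order: the coumarin bicycle is bought as umbelliferone; the cyclohexane ring is the only ring made, in step 6.

Key step: step 6

Assumption: the given configuration is read as side chain cis to the C6 methyl and C5 methyl cis to the aryloxymethyl group ((1S,2S,3S) in the name of 22), and compound 8 is taken as purchasable (otherwise one N-acylation of the parent oxazolidinone with chloroacetyl chloride).

**Route**

Step 1
Reactants: 1 but-2-yn-1-ol
Product: 3 (2Z)-3-iodo-2-methylbut-2-en-1-ol, via cyclic alkenylmagnesium alkoxide 2 (not isolated)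
Conditions: MeMgBr (3 equiv), CuI (10 mol%), THF, 0 °C → reflux; then I2, THF, −78 → 0 °C
Reagents that add atoms: methylmagnesium bromide, C[Mg]Br; iodine, II
Why: Copper-catalysed anti-carbomagnesiation of the propargylic alkoxide delivers methyl to C2 and magnesium to C3 inside a five-membered chelate, so iodinolysis with retention should give the Z tetrasubstituted alkenyl iodide with iodine cis to CH2OH.

Step 2
Reactants: 3 (2Z)-3-iodo-2-methylbut-2-en-1-ol; 4 tributyl(ethenyl)stannane
Product: 5 (2Z)-2,3-dimethylpenta-2,4-dien-1-ol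
Conditions: Pd(PPh3)4 (5 mol%), CuI (10 mol%), DMF, 35 °C, dark
Reagents that add atoms: none
Why: Stille cross-coupling proceeds with retention of alkene geometry and so should place the vinyl group cis to CH2OH (Z diene), the low temperature avoiding a 1,5-hydrogen shift of the Z dienol.

Step 3
Reactants: 5 (2Z)-2,3-dimethylpenta-2,4-dien-1-ol; 6 umbelliferone (7-hydroxy-2H-chromen-2-one)
Product: 7 7-{[(2Z)-2,3-dimethylpenta-2,4-dien-1-yl]oxy}-2H-chromen-2-one
Conditions: PPh3, DIAD, THF, 0 °C → rt
Reagents that add atoms: none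
Why: Mitsunobu etherification of a primary allylic alcohol with the acidic phenol umbelliferone should give the aryl ether by direct SN2 displacement while this carbon is still allylic and unhindered, before it becomes neopentylic.

Step 4
Reactants: 8 (4R)-4-benzyl-3-(chloroacetyl)-1,3-oxazolidin-2-one
Product: 10 (4R)-4-benzyl-3-[(triphenyl-λ5-phosphanylidene)acetyl]-1,3-oxazolidin-2-one, via acylmethylphosphonium chloride 9 (not isolated)
Conditions: PPh3, toluene, 80 °C; then aq. Na2CO3, CH2Cl2, rt
Reagents that add atoms: triphenylphosphine, c1ccc(cc1)P(c1ccccc1)c1ccccc1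
Why: SN2 quaternisation of triphenylphosphine by the α-chloro imide and deprotonation of the acidic CH2 of the salt by carbonate should give the imide-stabilised ylide without opening the oxazolidinone.

Step 5
Reactants: 10 (4R)-4-benzyl-3-[(triphenyl-λ5-phosphanylidene)acetyl]-1,3-oxazolidin-2-one; 11 2-methylpropanoyl chloride
Product: 13 (4R)-4-benzyl-3-(4-methylpenta-2,3-dienoyl)-1,3-oxazolidin-2-one, via dimethylketene 12 (not isolated)
Conditions: Et3N, CH2Cl2, 0 °C → rt, slow addition of 11
Reagents that add atoms: none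
Why: Triethylamine dehydrochlorinates the acid chloride to dimethylketene, whose C=O undergoes Wittig olefination with the stabilised ylide to give the 1,1-dimethylallene (allene synthesis by the ketene Wittig reaction).

Step 6
Reactants: 7 7-{[(2Z)-2,3-dimethylpenta-2,4-dien-1-yl]oxy}-2H-chromen-2-one; 13 (4R)-4-benzyl-3-(4-methylpenta-2,3-dienoyl)-1,3-oxazolidin-2-one
Product: 14 (4R)-4-benzyl-3-{[(1S,2R)-2,3-dimethyl-2-{[(2-oxo-2H-chromen-7-yl)oxy]methyl}-6-(propan-2-ylidene)cyclohex-3-en-1-yl]carbonyl}-1,3-oxazolidin-2-one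
Conditions: Et2AlCl (2.5 equiv), CH2Cl2, −78 → −30 °C
Reagents that add atoms: none
Why: Chelation of Et2AlCl by both imide carbonyls gives the cationic s-cis dienophile, and the diene adds across its allenic Cα=Cβ bond in an asynchronous concerted [4+2] cycloaddition in which the unsubstituted CH2 terminus bonds to the central allene carbon (C3–C2) and the fully substituted terminus to the α-carbon (C6–C1), the closest precedents being Et2AlCl-promoted Diels–Alder reactions of chiral N-enoyl oxazolidinones and Lewis-acid-promoted Diels–Alder reactions of allenic esters. The cyclohexene ring closes in this single intermolecular suprafacial [4+2] event. C1 is set by the auxiliary, whose benzyl group shields one face of the chelated dienophile so that the diene should add to the Cα-Re face; C6 is set relative to C1 by the endo rule together with the Z diene geometry, which places the outside methyl cis and the inside aryloxymethyl group trans to the acyl group. The step needs regioselectivity, selectivity for the α,β over the β,γ allene bond, and endo selectivity: the first two follow from the large LUMO coefficient at the central carbon and from the γ-methyl groups, which leave room only for the CH2 terminus, and endo addition is the normal outcome for the aluminium chelate. The untouched allene bond emerges as the exocyclic isopropylidene, so ring, quaternary centre, C1 stereocentre and tetrasubstituted alkene should all arise here; the extra Lewis acid allows for one equivalent bound by the coumarin carbonyl.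

Step 7
Reactants: 14 the Diels–Alder adduct
Product: 15 [(1S,2R)-2,3-dimethyl-2-{[(2-oxo-2H-chromen-7-yl)oxy]methyl}-6-(propan-2-ylidene)cyclohex-3-en-1-yl]methanol
Conditions: NaBH4, THF/H2O (4:1), 0 °C → rt
Reagents that add atoms: none
Why: Borohydride reduction at the exocyclic imide carbonyl (reductive removal of the oxazolidinone auxiliary) is much faster than attack on the coumarin lactone and does not enolise C1, so the primary alcohol should form with C1 and C6 unchanged.

Step 8
Reactants: 15 the cyclohexenylmethanol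
Product: 16 [(1S,2S,3S)-2,3-dimethyl-2-{[(2-oxo-2H-chromen-7-yl)oxy]methyl}-6-(propan-2-ylidene)cyclohexyl]methanol
Conditions: [Rh(nbd)(dppb)]BF4 (nbd = norbornadiene, dppb = 1,4-bis(diphenylphosphino)butane; 10 mol%), H2 (50 bar), CH2Cl2, rt
Reagents that add atoms: none
Why: Hydroxyl-directed homogeneous hydrogenation: allylic 1,3-strain against the isopropylidene holds C1–CH2OH axial on the face opposite the aryloxymethyl group, the cationic rhodium bound to this hydroxyl delivers H2 to that face of C4=C5 and so should set C5 with its methyl cis to CH2OAr, while the tetrasubstituted isopropylidene and the coumarin double bond are not reduced by this catalyst.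

Step 9
Reactants: 16 the cyclohexylmethanol; 17 (triphenyl-λ5-phosphanylidene)acetaldehyde
Product: 19 (2E)-3-[(1S,2S,3S)-2,3-dimethyl-2-{[(2-oxo-2H-chromen-7-yl)oxy]methyl}-6-(propan-2-ylidene)cyclohexyl]prop-2-enal, via cyclohexanecarbaldehyde 18 (not isolated)
Conditions: Dess–Martin periodinane, NaHCO3, CH2Cl2, 0 °C; then 17, toluene, 60 °C
Reagents that add atoms: none
Why: Buffered Dess–Martin oxidation gives the β,γ-unsaturated aldehyde without base, and Wittig olefination with the stabilised formyl ylide, a weak base, should give the E enal before C1 can epimerise or the exocyclic alkene can move into conjugation.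

Step 10
Reactants: 19 the enal
Product: 20 (2E)-3-[(1S,2S,3S)-2,3-dimethyl-2-{[(2-oxo-2H-chromen-7-yl)oxy]methyl}-6-(propan-2-ylidene)cyclohexyl]prop-2-en-1-ol
Conditions: NaBH4, CeCl3·7H2O, MeOH, −20 °C
Reagents that add atoms: none
Why: Luche reduction, the cerium-assisted 1,2-reduction of an enal, should give the allylic alcohol and leave the coumarin untouched.

Step 11
Reactants: 20 the allylic alcohol
Product: 21 3-[(1S,2S,3S)-2,3-dimethyl-2-{[(2-oxo-2H-chromen-7-yl)oxy]methyl}-6-(propan-2-ylidene)cyclohexyl]propan-1-ol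
Conditions: [Rh(nbd)(dppb)]BF4 (5 mol%), H2 (20 bar), CH2Cl2, rt
Reagents that add atoms: none
Why: Hydroxyl-directed hydrogenation of the disubstituted allylic alkene with the cationic rhodium catalyst is fast, whereas the tetrasubstituted isopropylidene and the coumarin double bond should stay intact; no stereocentre is touched.

Step 12
Reactants: 21 the primary alcohol
Product: 22 3-[(1S,2S,3S)-2,3-dimethyl-2-{[(2-oxo-2H-chromen-7-yl)oxy]methyl}-6-(propan-2-ylidene)cyclohexyl]propyl acetate (target)
Conditions: Ac2O, pyridine, DMAP (cat.), CH2Cl2, rt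
Reagents that add atoms: acetic anhydride, CC(=O)OC(C)=O
Why: Acylation of the primary alcohol with acetic anhydride under nucleophilic catalysis by DMAP should give the acetate.

**Compound list**

1 | but-2-yn-1-ol | CC#CCO | starting material
2 | 3,4-dimethyl-2,5-dihydro-1,2-oxamagnesole (cyclic alkenylmagnesium alkoxide) | CC1=C(C)CO[Mg]1 | intermediate
3 | (2Z)-3-iodo-2-methylbut-2-en-1-ol | C/C(I)=C(\C)CO | intermediate
4 | tributyl(ethenyl)stannane | C=C[Sn](CCCC)(CCCC)CCCC | starting material
5 | (2Z)-2,3-dimethylpenta-2,4-dien-1-ol | C=C/C(C)=C(/C)CO | intermediate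
6 | umbelliferone (7-hydroxy-2H-chromen-2-one) | Oc1ccc2ccc(=O)oc2c1 | starting material
7 | 7-{[(2Z)-2,3-dimethylpenta-2,4-dien-1-yl]oxy}-2H-chromen-2-one | C=C/C(C)=C(/C)COc1ccc2ccc(=O)oc2c1 | intermediate
8 | (4R)-4-benzyl-3-(chloroacetyl)-1,3-oxazolidin-2-one | O=C(CCl)N1C(=O)OC[C@H]1Cc1ccccc1 | starting material
9 | {2-[(4R)-4-benzyl-2-oxo-1,3-oxazolidin-3-yl]-2-oxoethyl}(triphenyl)phosphonium chloride | [Cl-].O=C(C[P+](c1ccccc1)(c1ccccc1)c1ccccc1)N1C(=O)OC[C@H]1Cc1ccccc1 | intermediate
10 | (4R)-4-benzyl-3-[(triphenyl-λ5-phosphanylidene)acetyl]-1,3-oxazolidin-2-one | O=C(C=P(c1ccccc1)(c1ccccc1)c1ccccc1)N1C(=O)OC[C@H]1Cc1ccccc1 | intermediate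
11 | 2-methylpropanoyl chloride | CC(C)C(Cl)=O | starting material
12 | dimethylketene | CC(C)=C=O | intermediate
13 | (4R)-4-benzyl-3-(4-methylpenta-2,3-dienoyl)-1,3-oxazolidin-2-one | CC(C)=C=CC(=O)N1C(=O)OC[C@H]1Cc1ccccc1 | intermediate
14 | (4R)-4-benzyl-3-{[(1S,2R)-2,3-dimethyl-2-{[(2-oxo-2H-chromen-7-yl)oxy]methyl}-6-(propan-2-ylidene)cyclohex-3-en-1-yl]carbonyl}-1,3-oxazolidin-2-one | O=C([C@H]1C(=C(C)C)CC=C(C)[C@]1(C)COc1ccc2ccc(=O)oc2c1)N1C(=O)OC[C@H]1Cc1ccccc1 | intermediate
15 | [(1S,2R)-2,3-dimethyl-2-{[(2-oxo-2H-chromen-7-yl)oxy]methyl}-6-(propan-2-ylidene)cyclohex-3-en-1-yl]methanol | OC[C@H]1C(=C(C)C)CC=C(C)[C@]1(C)COc1ccc2ccc(=O)oc2c1 | intermediate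
16 | [(1S,2S,3S)-2,3-dimethyl-2-{[(2-oxo-2H-chromen-7-yl)oxy]methyl}-6-(propan-2-ylidene)cyclohexyl]methanol | OC[C@H]1C(=C(C)C)CC[C@H](C)[C@]1(C)COc1ccc2ccc(=O)oc2c1 | intermediate
17 | (triphenyl-λ5-phosphanylidene)acetaldehyde | O=CC=P(c1ccccc1)(c1ccccc1)c1ccccc1 | starting material
18 | (1S,2S,3S)-2,3-dimethyl-2-{[(2-oxo-2H-chromen-7-yl)oxy]methyl}-6-(propan-2-ylidene)cyclohexane-1-carbaldehyde | O=C[C@H]1C(=C(C)C)CC[C@H](C)[C@]1(C)COc1ccc2ccc(=O)oc2c1 | intermediate
19 | (2E)-3-[(1S,2S,3S)-2,3-dimethyl-2-{[(2-oxo-2H-chromen-7-yl)oxy]methyl}-6-(propan-2-ylidene)cyclohexyl]prop-2-enal | O=C/C=C/[C@H]1C(=C(C)C)CC[C@H](C)[C@]1(C)COc1ccc2ccc(=O)oc2c1 | intermediate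
20 | (2E)-3-[(1S,2S,3S)-2,3-dimethyl-2-{[(2-oxo-2H-chromen-7-yl)oxy]methyl}-6-(propan-2-ylidene)cyclohexyl]prop-2-en-1-ol | OC/C=C/[C@H]1C(=C(C)C)CC[C@H](C)[C@]1(C)COc1ccc2ccc(=O)oc2c1 | intermediate
21 | 3-[(1S,2S,3S)-2,3-dimethyl-2-{[(2-oxo-2H-chromen-7-yl)oxy]methyl}-6-(propan-2-ylidene)cyclohexyl]propan-1-ol | OCCC[C@H]1C(=C(C)C)CC[C@H](C)[C@]1(C)COc1ccc2ccc(=O)oc2c1 | intermediate
22 | 3-[(1S,2S,3S)-2,3-dimethyl-2-{[(2-oxo-2H-chromen-7-yl)oxy]methyl}-6-(propan-2-ylidene)cyclohexyl]propyl acetate | CC(=O)OCCC[C@H]1C(=C(C)C)CC[C@H](C)[C@]1(C)COc1ccc2ccc(=O)oc2c1 | target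

**Step count and risks**

Total step count: 12. Longest linear sequence: 10 steps (steps 1–3 and 6–12).

Steps most likely to fail:

Step 6 (Diels–Alder reaction). The Z diene reaches its s-cis rotamer only against the inside CH2OAr group, so after the first C–C bond the second may not close to the six-membered ring; the pair may then collapse to a cyclobutane, or the diene may oligomerise under the Lewis acid. The fallback sets out from 3 and adds a removable 2-silyl group that destabilises the s-trans rotamer while keeping the same orientation. Negishi coupling of 3 with [1-(trimethylsilyl)ethenyl]zinc bromide (from (1-bromoethenyl)trimethylsilane, Mg, then ZnBr2; Pd(PPh3)4, THF) should give (2Z)-2,3-dimethyl-4-(trimethylsilyl)penta-2,4-dien-1-ol F1. Mitsunobu etherification with 6 should give 7-{[(2Z)-2,3-dimethyl-4-(trimethylsilyl)penta-2,4-dien-1-yl]oxy}-2H-chromen-2-one F2. Cycloaddition with 13 under the conditions of step 6 should give the 4-(trimethylsilyl)cyclohexene adduct F3, and protodesilylation of this vinylsilane (CF3CO2H, CH2Cl2, 0 °C) comes back to the route at 14.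

Step 8 (directed hydrogenation). Hydrogen delivery may be weak or misdirected: the hydroxyl is two carbons further from the alkene than in the classical homoallylic cases, so hydrogen may enter from the aryloxymethyl face or the catalyst may isomerise the alkenes. The fallback goes from 15 to 16 by radical hydrogen-atom-transfer hydrogenation (Mn(dpm)3, dpm = dipivaloylmethanate; PhSiH3, t-BuOOH, i-PrOH, rt). This attacks the trisubstituted alkene in preference to the tetrasubstituted one and should give the thermodynamically preferred C5 epimer: with the C1 substituent held axial by allylic 1,3-strain, the equatorial C5 methyl trans to it is favoured. This fallback makes no new compound (F0).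

Step 9 (oxidation and Wittig olefination). The hindered β,γ-unsaturated aldehyde may enolise before it is olefinated, which would epimerise C1 or move the exocyclic double bond into conjugation. The fallback sets out from 16 and avoids any carbonyl group at this position. Appel iodination (I2, PPh3, imidazole, toluene, 60 °C) should give 7-{[(1S,2S,6S)-2-(iodomethyl)-1,6-dimethyl-3-(propan-2-ylidene)cyclohexyl]methoxy}-2H-chromen-2-one F4. Giese radical addition to 4,4,5,5-tetramethyl-2-vinyl-1,3,2-dioxaborolane ((Me3Si)3SiH, AIBN, benzene, 80 °C) should give 2-{3-[(1S,2S,3S)-2,3-dimethyl-2-{[(2-oxo-2H-chromen-7-yl)oxy]methyl}-6-(propan-2-ylidene)cyclohexyl]propyl}-4,4,5,5-tetramethyl-1,3,2-dioxaborolane F5. Oxidation of the C–B bond (NaBO3·4H2O, THF/H2O, rt) comes back to the route at 21, replacing steps 9–11.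

**Further compounds**

F1 | step 6 | (2Z)-2,3-dimethyl-4-(trimethylsilyl)penta-2,4-dien-1-ol | C=C([Si](C)(C)C)/C(C)=C(/C)CO
F2 | step 6 | 7-{[(2Z)-2,3-dimethyl-4-(trimethylsilyl)penta-2,4-dien-1-yl]oxy}-2H-chromen-2-one | C=C([Si](C)(C)C)/C(C)=C(/C)COc1ccc2ccc(=O)oc2c1
F3 | step 6 | (4R)-4-benzyl-3-{[(1S,2R)-2,3-dimethyl-2-{[(2-oxo-2H-chromen-7-yl)oxy]methyl}-6-(propan-2-ylidene)-4-(trimethylsilyl)cyclohex-3-en-1-yl]carbonyl}-1,3-oxazolidin-2-one | O=C([C@H]1C(=C(C)C)CC([Si](C)(C)C)=C(C)[C@]1(C)COc1ccc2ccc(=O)oc2c1)N1C(=O)OC[C@H]1Cc1ccccc1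
F0 | step 8 | none | none
F4 | step 9 | 7-{[(1S,2S,6S)-2-(iodomethyl)-1,6-dimethyl-3-(propan-2-ylidene)cyclohexyl]methoxy}-2H-chromen-2-one | IC[C@H]1C(=C(C)C)CC[C@H](C)[C@]1(C)COc1ccc2ccc(=O)oc2c1
F5 | step 9 | 2-{3-[(1S,2S,3S)-2,3-dimethyl-2-{[(2-oxo-2H-chromen-7-yl)oxy]methyl}-6-(propan-2-ylidene)cyclohexyl]propyl}-4,4,5,5-tetramethyl-1,3,2-dioxaborolane | CC1(C)OB(CCC[C@H]2C(=C(C)C)CC[C@H](C)[C@]2(C)COc2ccc3ccc(=O)oc3c2)OC1(C)C
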